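**Plan**

1. Retrosynthesis: the hydroxyquinone is taken back to its tert-butyl ether and then to a para-silyloxyphenol. The ring bond between C1 (the carbonyl carbon next to the C2 oxygen) and C6 (the only ring CH) is cut to a dienylketene, which folds back to a cyclobutenone.
2. Enabling feature: ring atoms C1–C4 of the quinone (C=O, C–O, C–alkyl, C=O) are the four carbons of a squaric ester, and C5(OMe)=C6H is a 1-methoxyvinyl group. C1 can therefore be a ketene carbon set free by opening the strained four-membered ring.
3. Further cuts: C4–C5 (1-methoxyvinyllithium onto a squarate carbonyl) and C3–CH2 of the side chain (organolithium 1,2-addition, then 1,3-carbonyl transposition). This order places the side chain next to the vinyl carbinol, which direct addition to an alkylcyclobutenedione would not do.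
4. Forward: chlorohydrin; squarate–vinyllithium adduct; side-chain addition and transposition; acetylation; ring expansion (the only ring-forming step, four-membered ring to six-membered ring); oxidation; tert-butyl cleavage.
5. Stereochemistry: the single stereocentre comes from (R)-epichlorohydrin and is never a reacting centre.

Key step: step 5

Assumption: di-tert-butyl squarate is taken as a purchasable squaric ester; the ring carbon carrying the silyloxy group in 8 and 10–13 forms in both configurations and is drawn without a descriptor, because it becomes planar in step 5.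

**Route**

Step 1
Reactants: 1 (R)-epichlorohydrin; 2 decylmagnesium bromide
Product: 3 (R)-1-chlorotridecan-2-ol
Conditions: CuI (10 mol %), THF, −40 → −20 °C; aq NH4Cl
Reagents that add atoms: none
Why: Copper-catalysed Grignard opening of the epoxide at its unsubstituted carbon (SN2) does not touch the stereocentre, so 3 keeps the spatial arrangement and the (R) descriptor of 1, and the low temperature keeps the magnesium chloro alkoxide from closing back to an epoxide.

Step 2
Reactants: 4 methyl vinyl ether; 5 di-tert-butyl squarate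
Product: 8 2,3-di-tert-butoxy-4-(tert-butyldimethylsilyloxy)-4-(1-methoxyethenyl)cyclobut-2-en-1-one (racemic), via 1-methoxyvinyllithium 6 (not isolated), via lithium alkoxide adduct 7 (not isolated)
Conditions: 4 (1.5 equiv), t-BuLi, THF, −78 → 0 °C; 5, THF, −78 °C; TBSOTf, −78 → 0 °C
Reagents that add atoms: tert-butyldimethylsilyl trifluoromethanesulfonate, CC(C)(C)[Si](C)(C)OS(=O)(=O)C(F)(F)F
Why: alpha-Lithiation of the vinyl ether gives a vinyllithium that adds 1,2 to one of the two equivalent carbonyls of the squarate (mono-addition at −78 °C is the normal outcome for squaric esters), and the bulky silyl group on the tertiary oxygen blocks this carbinol from later ionisation and resists O-to-O migration.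

Step 3
Reactants: 3 (R)-1-chlorotridecan-2-ol; 8 silylated squarate adduct
Product: 12 2-tert-butoxy-4-(tert-butyldimethylsilyloxy)-3-[(2R)-2-hydroxytridecyl]-4-(1-methoxyethenyl)cyclobut-2-en-1-one (both configurations at ring C4), via lithium (S)-1-lithiotridecan-2-olate 9 (not isolated), via dilithium diolate adduct 10 (not isolated), via side-chain trifluoroacetate 11 (not isolated)
Conditions: 3, n-BuLi then LiC10H8 (lithium naphthalenide, 2 equiv), THF, −78 °C; 8, −78 °C; (CF3CO)2O, −78 °C; Et3N, −78 → 0 °C; MeOH, NaHCO3, 0 °C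
Reagents that add atoms: none
Why: Reductive lithiation of the lithium chloro alkoxide gives a beta-oxido organolithium (lithium oxide is too poor a leaving group for beta-elimination at −78 °C), which adds 1,2 to the only carbonyl of 8; trifluoroacetylation makes the new tertiary oxygen a leaving group, and its ionisation, assisted by the vinylogous tert-butoxy group with loss of 2-methylpropene, is a Stork–Danheiser-type 1,3-carbonyl transposition that can only occur at this carbinol because the other one is silylated, the side-chain stereocentre being a spectator and its trifluoroacetate being removed by methanolysis.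

Step 4
Reactants: 12 hydroxy cyclobutenone
Product: 13 (2R)-1-[2-tert-butoxy-4-(tert-butyldimethylsilyloxy)-4-(1-methoxyethenyl)-3-oxocyclobut-1-en-1-yl]tridecan-2-yl acetate (both configurations at ring C4)
Conditions: Ac2O, pyridine, DMAP (cat.), CH2Cl2, 0 °C → rt
Reagents that add atoms: acetic anhydride, CC(=O)OC(C)=O
Why: Standard DMAP-catalysed acetylation of the only free hydroxyl group, with retention at the stereocentre because no bond to it is broken.

Step 5
Reactants: 13 acetoxy cyclobutenone
Product: 16 (2R)-1-[2-tert-butoxy-6-(tert-butyldimethylsilyloxy)-3-hydroxy-5-methoxyphenyl]tridecan-2-yl acetate, via dienylketene 14 (not isolated), via cyclohexa-2,4-dienone 15 (not isolated)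
Conditions: toluene (0.01 M, degassed), 110 °C
Reagents that add atoms: none
Why: Heating opens the strained four-membered ring of 13 by conrotatory 4π electrocyclic cleavage of the C1–C4 bond to the dienylketene 14, whose ketene carbon (the former C1, flanked by the tert-butoxy carbon) then bonds to the terminal CH2 of the 1-methoxyvinyl group in a 6π electrocyclisation to give dienone 15, and enolisation gives the phenol 16. The closest known reaction type is the thermal Moore-type ring expansion of 4-alkenyl-4-oxycyclobutenones to hydroquinone derivatives. The six-membered ring is closed in a thermally allowed disrotatory 6π electrocyclic mode in which all six ring atoms belong to the ketene–diene system. No stereocentre is created; the ring carbon bearing the silyloxy group becomes planar, so both epimers of 13 converge on one product and the side-chain stereocentre is a spectator. The step needs the vinyl group to end up cis to the ketene, which the silyloxy donor on C4 secures by rotating outward in the ring opening (torquoselectivity), and it needs the right ring regiochemistry, which follows from the positions that the tert-butoxy group (C2) and the side chain (C3) take on the cyclobutenone in step 3. Relief of ring strain and aromatisation should make the sequence irreversible.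

Step 6
Reactants: 16 para-silyloxyphenol
Product: 17 (2R)-1-(2-tert-butoxy-5-methoxy-3,6-dioxocyclohexa-1,4-dien-1-yl)tridecan-2-yl acetate
Conditions: PhI(OAc)2, MeCN–H2O, 0 °C
Reagents that add atoms: none
Why: Oxidation of a para-silyloxyphenol by a trivalent iodine reagent gives the para-quinone by loss of the silyl group from oxygen (oxidative desilylation), which leaves the tert-butyl vinylogous ester, the methoxy group and the acetate alone.

Step 7
Reactants: 17 tert-butoxyquinone
Product: 18 (2R)-1-(2-hydroxy-5-methoxy-3,6-dioxocyclohexa-1,4-dien-1-yl)tridecan-2-yl acetate (CNP0258436.1)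
Conditions: CF3CO2H, CH2Cl2, 0 °C → rt
Reagents that add atoms: none
Why: Acid-mediated cleavage of the tert-butyl vinylogous ester (loss of the tert-butyl cation as 2-methylpropene) is the known way from tert-butoxyquinones to hydroxyquinones and spares the methyl vinylogous ester and the secondary acetate.

**Compound list**

1 | (R)-epichlorohydrin | ClC[C@H]1CO1 | starting material
2 | decylmagnesium bromide | CCCCCCCCCC[Mg]Br | starting material
3 | (R)-1-chlorotridecan-2-ol | CCCCCCCCCCC[C@H](CCl)O | intermediate
4 | methyl vinyl ether | COC=C | starting material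
5 | di-tert-butyl squarate (3,4-di-tert-butoxycyclobut-3-ene-1,2-dione) | CC(C)(C)OC1=C(OC(C)(C)C)C(=O)C1=O | starting material
6 | 1-methoxyvinyllithium (not isolated) | [Li]C(=C)OC | intermediate
7 | lithium 2,3-di-tert-butoxy-1-(1-methoxyethenyl)-4-oxocyclobut-2-en-1-olate (not isolated) | [Li]OC1(C(=C)OC)C(OC(C)(C)C)=C(OC(C)(C)C)C1=O | intermediate
8 | 2,3-di-tert-butoxy-4-(tert-butyldimethylsilyloxy)-4-(1-methoxyethenyl)cyclobut-2-en-1-one (racemic) | CC(C)(C)[Si](C)(C)OC1(C(=C)OC)C(OC(C)(C)C)=C(OC(C)(C)C)C1=O | intermediate
9 | lithium (S)-1-lithiotridecan-2-olate (not isolated; same spatial arrangement as 3, the descriptor changes only because lithium ranks below carbon) | CCCCCCCCCCC[C@H](C[Li])O[Li] | intermediate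
10 | dilithium salt of 2,3-di-tert-butoxy-4-(tert-butyldimethylsilyloxy)-1-[(2R)-2-hydroxytridecyl]-4-(1-methoxyethenyl)cyclobut-2-en-1-ol (not isolated) | CCCCCCCCCCC[C@H](CC1(O[Li])C(OC(C)(C)C)=C(OC(C)(C)C)C1(O[Si](C)(C)C(C)(C)C)C(=C)OC)O[Li] | intermediate
11 | (2R)-1-[2-tert-butoxy-4-(tert-butyldimethylsilyloxy)-4-(1-methoxyethenyl)-3-oxocyclobut-1-en-1-yl]tridecan-2-yl trifluoroacetate (not isolated) | CCCCCCCCCCC[C@H](CC1=C(OC(C)(C)C)C(=O)C1(O[Si](C)(C)C(C)(C)C)C(=C)OC)OC(=O)C(F)(F)F | intermediate
12 | 2-tert-butoxy-4-(tert-butyldimethylsilyloxy)-3-[(2R)-2-hydroxytridecyl]-4-(1-methoxyethenyl)cyclobut-2-en-1-one | CCCCCCCCCCC[C@H](CC1=C(OC(C)(C)C)C(=O)C1(O[Si](C)(C)C(C)(C)C)C(=C)OC)O | intermediate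
13 | (2R)-1-[2-tert-butoxy-4-(tert-butyldimethylsilyloxy)-4-(1-methoxyethenyl)-3-oxocyclobut-1-en-1-yl]tridecan-2-yl acetate | CCCCCCCCCCC[C@H](CC1=C(OC(C)(C)C)C(=O)C1(O[Si](C)(C)C(C)(C)C)C(=C)OC)OC(C)=O | intermediate
14 | dienylketene, 3-[(2R)-2-acetoxytridecyl]-2-tert-butoxy-4-(tert-butyldimethylsilyloxy)-5-methoxyhexa-1,3,5-trien-1-one, vinyl group cis to the ketene (not isolated) | O=C=C(OC(C)(C)C)/C(C[C@@H](CCCCCCCCCCC)OC(C)=O)=C(\C(=C)OC)O[Si](C)(C)C(C)(C)C | intermediate
15 | (2R)-1-[2-tert-butoxy-6-(tert-butyldimethylsilyloxy)-5-methoxy-3-oxocyclohexa-1,5-dien-1-yl]tridecan-2-yl acetate (not isolated) | CCCCCCCCCCC[C@H](CC1=C(OC(C)(C)C)C(=O)CC(OC)=C1O[Si](C)(C)C(C)(C)C)OC(C)=O | intermediate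
16 | (2R)-1-[2-tert-butoxy-6-(tert-butyldimethylsilyloxy)-3-hydroxy-5-methoxyphenyl]tridecan-2-yl acetate | CCCCCCCCCCC[C@H](Cc1c(OC(C)(C)C)c(O)cc(OC)c1O[Si](C)(C)C(C)(C)C)OC(C)=O | intermediate
17 | (2R)-1-(2-tert-butoxy-5-methoxy-3,6-dioxocyclohexa-1,4-dien-1-yl)tridecan-2-yl acetate | CCCCCCCCCCC[C@H](CC1=C(OC(C)(C)C)C(=O)C=C(OC)C1=O)OC(C)=O | intermediate
18 | (2R)-1-(2-hydroxy-5-methoxy-3,6-dioxocyclohexa-1,4-dien-1-yl)tridecan-2-yl acetate | CCCCCCCCCCC[C@H](CC1=C(O)C(=O)C=C(OC)C1=O)OC(C)=O | target

**Step count and risks**

Total step count: 7. Longest linear sequence: 6 (steps 2–7, or steps 1 and 3–7).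

Steps most likely to fail:

Step 3. Two processes are at risk. The C,O-dilithio reagent 9 may undergo beta-elimination (to tridec-1-ene) before it adds, or add only slowly to the hindered carbonyl of 8. The enol ether may also be attacked by the anhydride or by liberated acid during the ionisation. The fallback sets out from 8 and comes back at 12. Tridecan-2-one is deprotonated at its methyl group (LiN(i-Pr)2, THF, −78 °C) to the kinetic enolate lithium tridec-1-en-2-olate F1, which has no beta leaving group. It is added to 8 to give the lithium aldolate F2. Trapping with (CF3CO)2O and Et3N as in step 3 should give, by the same transposition, the keto cyclobutenone 2-tert-butoxy-4-(tert-butyldimethylsilyloxy)-4-(1-methoxyethenyl)-3-(2-oxotridecyl)cyclobut-2-en-1-one F3. An (R)-selective ketoreductase (NADPH, isopropanol as hydride source, pH 7 buffer) then reduces the side-chain ketone of F3 to 12.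

Step 5. The phenol formed may add to the 1-methoxyvinyl group of unreacted 13 (acetal formation), or the enol ether may be lost in other ways at 110 °C, consuming substrate before ring opening. The fallback sets out from 5 and comes back at 17; it leaves the enol ether out of the thermolysis and introduces the methoxy group afterwards. Vinyllithium (CH2=CHBr, t-BuLi) is added to 5 and the alkoxide is silylated as in step 2 to give 2,3-di-tert-butoxy-4-(tert-butyldimethylsilyloxy)-4-ethenylcyclobut-2-en-1-one F4. Addition of 9 and acylative transposition as in step 3 give the hydroxy cyclobutenone 2-tert-butoxy-4-(tert-butyldimethylsilyloxy)-4-ethenyl-3-[(2R)-2-hydroxytridecyl]cyclobut-2-en-1-one F5. Acetylation as in step 4 gives its acetate F6. Thermolysis in toluene at 110 °C gives the phenol (2R)-1-[2-tert-butoxy-6-(tert-butyldimethylsilyloxy)-3-hydroxyphenyl]tridecan-2-yl acetate F7. PhI(OAc)2 oxidation gives the quinone (2R)-1-(2-tert-butoxy-3,6-dioxocyclohexa-1,4-dien-1-yl)tridecan-2-yl acetate F8. Conjugate addition of MeOH to F8 (MeOH, ZnCl2, rt; re-oxidation with Ag2O) should occur at the ring CH para to the tert-butoxy carbon, the position activated by the carbonyl that the tert-butoxy group does not deactivate, and give 17.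

Step 6. The oxidant may attack the ortho carbon that bears the tert-butoxy group (ortho-quinone formation) or over-oxidise, in place of clean oxidative desilylation. The fallback sets out from 16 and comes back at 18; the protecting groups are removed before the oxidation. CF3CO2H in CH2Cl2 cleaves the aryl tert-butyl ether to the catechol (2R)-1-[6-(tert-butyldimethylsilyloxy)-2,3-dihydroxy-5-methoxyphenyl]tridecan-2-yl acetate F9. Bu4NF/AcOH in THF under argon removes the silyl group to give the triol (2R)-1-(2,3,6-trihydroxy-5-methoxyphenyl)tridecan-2-yl acetate F10. F10 is oxidised by air (O2, pH 7 phosphate buffer/MeCN) directly to 18, the hydroxy-para-quinone being the stable tautomer of the oxidation product.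

Further compounds
F1 | step 3 | lithium tridec-1-en-2-olate | [Li]OC(=C)CCCCCCCCCCC
F2 | step 3 | lithium 2,3-di-tert-butoxy-4-(tert-butyldimethylsilyloxy)-4-(1-methoxyethenyl)-1-(2-oxotridecyl)cyclobut-2-en-1-olate | [Li]OC1(CC(=O)CCCCCCCCCCC)C(OC(C)(C)C)=C(OC(C)(C)C)C1(O[Si](C)(C)C(C)(C)C)C(=C)OC
F3 | step 3 | 2-tert-butoxy-4-(tert-butyldimethylsilyloxy)-4-(1-methoxyethenyl)-3-(2-oxotridecyl)cyclobut-2-en-1-one | CCCCCCCCCCCC(=O)CC1=C(OC(C)(C)C)C(=O)C1(O[Si](C)(C)C(C)(C)C)C(=C)OC
F4 | step 5 | 2,3-di-tert-butoxy-4-(tert-butyldimethylsilyloxy)-4-ethenylcyclobut-2-en-1-one | CC(C)(C)[Si](C)(C)OC1(C=C)C(OC(C)(C)C)=C(OC(C)(C)C)C1=O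
F5 | step 5 | 2-tert-butoxy-4-(tert-butyldimethylsilyloxy)-4-ethenyl-3-[(2R)-2-hydroxytridecyl]cyclobut-2-en-1-one | CCCCCCCCCCC[C@H](CC1=C(OC(C)(C)C)C(=O)C1(O[Si](C)(C)C(C)(C)C)C=C)O
F6 | step 5 | (2R)-1-[2-tert-butoxy-4-(tert-butyldimethylsilyloxy)-4-ethenyl-3-oxocyclobut-1-en-1-yl]tridecan-2-yl acetate | CCCCCCCCCCC[C@H](CC1=C(OC(C)(C)C)C(=O)C1(O[Si](C)(C)C(C)(C)C)C=C)OC(C)=O
F7 | step 5 | (2R)-1-[2-tert-butoxy-6-(tert-butyldimethylsilyloxy)-3-hydroxyphenyl]tridecan-2-yl acetate | CCCCCCCCCCC[C@H](Cc1c(OC(C)(C)C)c(O)ccc1O[Si](C)(C)C(C)(C)C)OC(C)=O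
F8 | step 5 | (2R)-1-(2-tert-butoxy-3,6-dioxocyclohexa-1,4-dien-1-yl)tridecan-2-yl acetate | CCCCCCCCCCC[C@H](CC1=C(OC(C)(C)C)C(=O)C=CC1=O)OC(C)=O
F9 | step 6 | (2R)-1-[6-(tert-butyldimethylsilyloxy)-2,3-dihydroxy-5-methoxyphenyl]tridecan-2-yl acetate | CCCCCCCCCCC[C@H](Cc1c(O)c(O)cc(OC)c1O[Si](C)(C)C(C)(C)C)OC(C)=O
F10 | step 6 | (2R)-1-(2,3,6-trihydroxy-5-methoxyphenyl)tridecan-2-yl acetate | CCCCCCCCCCC[C@H](Cc1c(O)c(O)cc(OC)c1O)OC(C)=O
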